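The readings are simulated with constants of no real substance, and the scatter is random.

Let X be the clock. In fractions of the G charged, J and X both draw on G, and J also spends Q. Dividing the two rates removes time: J made per X made goes with the Q left. So Q falls exponentially in X, as a first-order signal falls in time.

| setting | spring | dawn | flask |
|---|---|---|---|
| G | 0.020 M | 0.020 M | 0.020 M |
| Q | 10 mM | 10 mM | 10.0 mM |
| D | 6 mM | 3 mM | 6.00 mM |
| remark | the very flask that is asked about, followed so far | run made earlier |  |
| time |  |  | 2.0 min |

- spring (time / s: G / %, X / %, J / %): 12.0: 47.2, 13.1, 9.8; 25.0: 31.9, 22.2, 16.1; 40.0: 20.8, 29.5, 19.5; 50.0: 16.5, 32.0, 21.5; 60.0: 11.6, 34.9, 23.1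
- dawn (time / s: G / %, X / %, J / %): 25.0: 40.3, 26.7, 17.2; 50.0: 21.2, 39.8, 24.7; 80.0: 9.7, 48.1, 27.8; 90.0: 8.0, 49.3, 27.7; 120: 3.5, 52.6, 28.8

(each reading ± 0.5 percentage points)

1. the largest share of what was charged as G, at 2.0 min belongs to (G / J / X)
2. the largest share itself, whichever of these holds it, in percent of the G charged

- the analysis behind the earlier runs scatters by 0.5 percentage points, standard deviation
- reactions considered so far: G + Q -> J; G -> X; G + D -> Z

With Q charged over G charged at 0.500, the last spring reading gives 0.563 and the last dawn reading 0.613 for X divided by the logarithm of Q charged over Q left. We carry their mean, 0.588, the X-constant: the X made, at this charge of G, while Q falls by a factor e, a selectivity factor in another form. As a test, the dawn X at 80.0 s gives J 27.9%, and the reading is 27.8%.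

The X-constant carries no time, so we take the pace from the spring readings. Extending the spring decay of G gives 2.05% at 2.0 min. At the last spring reading, the constant puts the part of X in what X and J take from G at 68.0%; holding that part over the further loss of G, we reckon X at 41.4%. The forecast says X at 41.2%, holding that “The mass balance is the key”.

The flask gives X at 42.1%, with J at 25.2%.

    G + Q → J (k = 1.50 L mol⁻¹ s⁻¹)
    G → X (k = 0.0180 s⁻¹)
    G + D → Z (k = 32.0 L mol⁻¹ s⁻¹)

Left until 20.0 min, this flask holds X at 44.0%. The X-constant turns its X at 2.0 min into J of 25.6%, against the 25.2% found. In the neighbour flask with 0.040 M of Q, the ratio of charges becomes 2.00, and its X of 18.1% gives J of 52.9%, against the 52.0% found.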